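The vessel was closed, stirred and isothermal, and the alder run, the very flask asked about, had been followed to 30.0 min.

all flasks: starting material 0.16 M; coupling partner 0.168 M; impurity 0.42 mM
- alder: second substrate 0.080 M; free catalyst 4 mM; the very flask that is asked about, followed so far
- flask: second substrate 0.0800 M; free catalyst 4.0 mM

alder run (percent of the starting material charged)

| time / min | target / % |
|---|---|
| 4.00 | 2.0 |
| 10.0 | 4.9 |
| 20.0 | 11.7 |
| 30.0 | 15.6 |

(scatter of a reading: 1 percentage point)

- apparent order in free catalyst when 20% of the starting material are converted (percent change of the rate of making target for one percent more free catalyst charged)
- factor on the rate of making target when 20% of the starting material are converted if free catalyst is charged twice over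

- the analysis behind the earlier runs scatters by 1 percentage point, standard deviation
- no earlier run changes the charge of free catalyst; that part of a forecast is a guess

In the alder flask target climbed steadily, about 0.832 mM/min on average over those minutes. Two numbers in that charge did not seem to go together: the impurity stood at 0.42 mM, far less than the 0.16 M of starting material, yet I could not call it negligible. The contradiction cleared once I changed the yardstick. If the impurity is a poison that binds free catalyst tightly, one for one, it must be held against the catalyst, and there it amounts to 10.5% of the charge. No run had varied the catalyst, so this was my assumption, with the rate taken as proportional to what stays working: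

working catalyst = 4.0 mM − 0.42 mM = 3.58 mM

loss order = 4.0 mM / 3.58 mM = 1.12

doubling factor = (8.00 mM − 0.42 mM) / 3.58 mM = 2.12

The loss order, the charge of free catalyst divided by the catalyst the impurity leaves working, stands above one because a fixed loss weighs less on a larger charge.

The forecast gave an order of 1 (0.6 to 1.25) and a factor of 2 (1.5 to 2.4); it granted that the impurity “could tie up about 10 % of the catalyst if it binds tightly”, but set against this other effects that would pull the order below one. My figures lay above its central values but inside its ranges.

The flask gave an order of 1.1 and a factor of 2.13, both within the forecast's tolerance.

    second substrate + free catalyst ⇌ catalyst intermediate B (K = 940 /M, k = 0.0390 /M/s)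
    coupling partner + catalyst intermediate A → free catalyst + target (k = 2.20 /M/s)
    starting material + free catalyst ⇌ catalyst intermediate A (K = 2.90 /M, k = 0.0410 /M/s)
    free catalyst + impurity → spent catalyst (k = 11.0 /M/s)
    coupling partner + catalyst intermediate B → free catalyst + second product (k = 0.0440 /M/s)

By 0.100 h the flask held impurity at 0% of its charge and spent catalyst at 10.5% of the catalyst charged. The loss order of 1.12 takes the catalyst outside spent catalyst as working, and at 0.500 h free catalyst, catalyst intermediate A and catalyst intermediate B together held 89.5% of the catalyst charged, of which free catalyst stood at 60.9%.

The data were computed with constants of no real substance; the scatter is artificial.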